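**Plan**

- Retrosynthesis: first the two O‑acetyl bonds and the phenol O‑benzyl bond are cut, then both CH2O carbons go back to ethyl esters. Next the C2–aryl bond is cut, which returns the O1/C2/C3/C3a/C7a ring to a flat benzofuran‑3‑carboxylate and an arylboronic acid. Last come the C5–CH2 bond of the side chain and the furan ring itself (O1–C2 and C3–C3a, from a salicylaldehyde and a diazoester).
- Forward: the furan ring is built on a brominated o‑vanillin core, the three‑carbon chain is joined by sp2–sp3 coupling, and the guaiacyl ring is then joined at C2 by dearomatising the furan ring. Reduction, acetylation and debenzylation finish the route.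
- Enabling feature: C2=C3 of the furan ring is a β‑aryloxy acrylate (O1–C2=C3–CO2Et) inside a ring that is only weakly aromatic. C2 can therefore accept an aryl–metal as a 1,4‑acceptor while the benzo ring stays intact; the C3 ester is the activating group and is later reduced to the CH2OAc carbon.
- Stereochemistry: C2 comes from the chiral diene–Rh catalyst (aryl to the Re face of C2). C3 comes from base equilibration α to the ester to the trans isomer. Neither centre is touched afterwards; (2S,3S) in the ester becomes (2S,3R) after reduction by a CIP priority change only.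

Key step: step 3

Remark: the target SMILES is read as the trans‑(2S,3R) isomer. The sense of induction of the diene ligand on this substrate class is not known in advance, so the ligand enantiomer is fixed by a pilot run.

**Route**

Step 1
Reactants: 1 5‑bromo‑2‑hydroxy‑3‑methoxybenzaldehyde; 2 ethyl diazoacetate
Product: 4 ethyl 5‑bromo‑7‑methoxy‑1‑benzofuran‑3‑carboxylate, via cyclic hemiacetal 3 (not isolated)
Conditions: HBF4·OEt2 (10 mol%), CH2Cl2, rt; then conc. H2SO4, rt
Reagents that add atoms: ethyl diazoacetate (2), CCOC(=O)C=[N+]=[N-]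
Why: Acid‑catalysed diazoester homologation of the salicylaldehyde (Roskamp‑type addition in which the electron‑rich aryl group undergoes the 1,2‑shift with loss of N2) gives an α‑formyl arylacetate that closes with the phenol to hemiacetal 3, and H2SO4 dehydrates it to the aromatic furan ring; no stereocentre survives.

Step 2
Reactants: 4 ethyl 5‑bromo‑7‑methoxy‑1‑benzofuran‑3‑carboxylate; 5 (3‑ethoxy‑3‑oxopropyl)zinc bromide
Product: 6 ethyl 5‑(3‑ethoxy‑3‑oxopropyl)‑7‑methoxy‑1‑benzofuran‑3‑carboxylate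
Conditions: Pd(OAc)2 (2 mol%), SPhos (4 mol%), THF, 50 °C
Reagents that add atoms: (3‑ethoxy‑3‑oxopropyl)zinc bromide (5), CCOC(=O)CC[Zn]Br
Why: Negishi sp2–sp3 cross‑coupling of the aryl bromide with an ester‑tolerant primary alkylzinc reagent; the bulky biarylphosphine should favour reductive elimination over β‑hydride elimination, and the C3 ester and C2–H are inert.

Step 3
Reactants: 6 ethyl 5‑(3‑ethoxy‑3‑oxopropyl)‑7‑methoxy‑1‑benzofuran‑3‑carboxylate; 7 [4‑(benzyloxy)‑3‑methoxyphenyl]boronic acid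
Product: 9 ethyl (2S,3S)‑2‑[4‑(benzyloxy)‑3‑methoxyphenyl]‑5‑(3‑ethoxy‑3‑oxopropyl)‑7‑methoxy‑2,3‑dihydro‑1‑benzofuran‑3‑carboxylate, via C3‑epimeric diester 8 (not isolated)
Conditions: 7 (3 equiv, in portions), [RhCl(C2H4)2]2 (2.5 mol%), chiral diene Ph‑bod* (5.5 mol%), KOH (10 mol%), dioxane/H2O 10:1, 80 °C; then solvent switch, NaOEt (0.2 equiv), EtOH, rt
Reagents that add atoms: [4‑(benzyloxy)‑3‑methoxyphenyl]boronic acid (7), COc1cc(B(O)O)ccc1OCc1ccccc1
Why: Proposed new method: transmetalation of 7 to the chiral diene–Rh(I)–OH complex gives an aryl–Rh species that binds the C2=C3 bond of 6 as an enoate and inserts with aryl to C2, giving a C3 rhodium oxa‑π‑allyl (also benzylic) that water protonates to release 8 and Rh–OH; the cost is only the small resonance energy of the furan ring, since the benzo ring stays aromatic. The closest known reaction type is the Hayashi–Miyaura Rh‑catalysed asymmetric 1,4‑addition of arylboronic acids to α,β‑unsaturated esters, coumarins and chromones (β‑aryloxy acceptors), together with catalytic dearomative conjugate additions to nitro‑activated benzofurans. No ring is closed: the existing O1–C2–C3–C3a–C7a ring is dearomatised. C2 is set by the catalyst, the chiral diene shielding one face of the planar heteroarene so that aryl is delivered to the C2 Re face, and C3 is set under thermodynamic control when NaOEt equilibrates 8 through the ester enolate to the trans isomer with aryl and ester anti. The step needs 1,4‑regioselectivity at the only conjugated position (the saturated chain ester is inert) and survival of the C2–O1 bond: β‑aryloxide loss from the C3 enolate would be a retro‑5‑endo‑trig opening with the C2–O bond orthogonal to the enolate π system, so epimerisation at C3 should not erode C2.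

Step 4
Reactants: 9 ethyl (2S,3S)‑2‑[4‑(benzyloxy)‑3‑methoxyphenyl]‑5‑(3‑ethoxy‑3‑oxopropyl)‑7‑methoxy‑2,3‑dihydro‑1‑benzofuran‑3‑carboxylate
Product: 10 3‑[(2S,3R)‑2‑[4‑(benzyloxy)‑3‑methoxyphenyl]‑3‑(hydroxymethyl)‑7‑methoxy‑2,3‑dihydro‑1‑benzofuran‑5‑yl]propan‑1‑ol
Conditions: LiAlH4 (2.5 equiv), THF, 0 °C to rt; aqueous NaOH work‑up
Reagents that add atoms: none
Why: Hydride (LiAlH4) reduction of both esters to primary alcohols; C2 is not acidic and C3 is already in its thermodynamic trans arrangement, so the configuration should be retained (the C3 descriptor changes from S to R only through the priority change CO2Et → CH2OH).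

Step 5
Reactants: 10 3‑[(2S,3R)‑2‑[4‑(benzyloxy)‑3‑methoxyphenyl]‑3‑(hydroxymethyl)‑7‑methoxy‑2,3‑dihydro‑1‑benzofuran‑5‑yl]propan‑1‑ol
Product: 11 3‑[(2S,3R)‑3‑(acetoxymethyl)‑2‑[4‑(benzyloxy)‑3‑methoxyphenyl]‑7‑methoxy‑2,3‑dihydro‑1‑benzofuran‑5‑yl]propyl acetate
Conditions: Ac2O (3 equiv), pyridine, DMAP (5 mol%), CH2Cl2, rt
Reagents that add atoms: acetic anhydride, CC(=O)OC(C)=O
Why: DMAP‑catalysed O‑acylation of the two primary alcohols; the phenol is masked as its benzyl ether, so only the two required acetates form and no stereocentre is touched.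

Step 6
Reactants: 11 3‑[(2S,3R)‑3‑(acetoxymethyl)‑2‑[4‑(benzyloxy)‑3‑methoxyphenyl]‑7‑methoxy‑2,3‑dihydro‑1‑benzofuran‑5‑yl]propyl acetate
Product: 12 3‑[(2S,3R)‑3‑(acetoxymethyl)‑2‑(4‑hydroxy‑3‑methoxyphenyl)‑7‑methoxy‑2,3‑dihydro‑1‑benzofuran‑5‑yl]propyl acetate
Conditions: H2 (1 atm), 10% Pd/C, EtOAc, rt, stopped at full conversion
Reagents that add atoms: none
Why: Pd‑catalysed hydrogenolysis of the aryl benzyl ether, which under neutral conditions at 1 atm should be cleaved much faster than the cyclic benzylic C2–O1 ether or the alkyl acetates, releasing the free phenol without change at C2 or C3.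

**Compound list**

1 | 5‑bromo‑2‑hydroxy‑3‑methoxybenzaldehyde | O=Cc1cc(Br)cc(OC)c1O | starting material
2 | ethyl diazoacetate | CCOC(=O)C=[N+]=[N-] | starting material
3 | ethyl 5‑bromo‑2‑hydroxy‑7‑methoxy‑2,3‑dihydro‑1‑benzofuran‑3‑carboxylate (cyclic hemiacetal, stereoisomer mixture, not isolated) | CCOC(=O)C1C(O)Oc2c(OC)cc(Br)cc21 | intermediate
4 | ethyl 5‑bromo‑7‑methoxy‑1‑benzofuran‑3‑carboxylate | CCOC(=O)c1coc2c(OC)cc(Br)cc12 | intermediate
5 | (3‑ethoxy‑3‑oxopropyl)zinc bromide (THF solution) | CCOC(=O)CC[Zn]Br | starting material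
6 | ethyl 5‑(3‑ethoxy‑3‑oxopropyl)‑7‑methoxy‑1‑benzofuran‑3‑carboxylate | CCOC(=O)CCc1cc(OC)c2occ(C(=O)OCC)c2c1 | intermediate
7 | [4‑(benzyloxy)‑3‑methoxyphenyl]boronic acid | COc1cc(B(O)O)ccc1OCc1ccccc1 | starting material
8 | ethyl (2S)‑2‑[4‑(benzyloxy)‑3‑methoxyphenyl]‑5‑(3‑ethoxy‑3‑oxopropyl)‑7‑methoxy‑2,3‑dihydro‑1‑benzofuran‑3‑carboxylate, C3 epimers (not isolated) | COc1cc([C@H]2Oc3c(OC)cc(CCC(=O)OCC)cc3C2C(=O)OCC)ccc1OCc1ccccc1 | intermediate
9 | ethyl (2S,3S)‑2‑[4‑(benzyloxy)‑3‑methoxyphenyl]‑5‑(3‑ethoxy‑3‑oxopropyl)‑7‑methoxy‑2,3‑dihydro‑1‑benzofuran‑3‑carboxylate (trans) | COc1cc([C@H]2Oc3c(OC)cc(CCC(=O)OCC)cc3[C@@H]2C(=O)OCC)ccc1OCc1ccccc1 | intermediate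
10 | 3‑[(2S,3R)‑2‑[4‑(benzyloxy)‑3‑methoxyphenyl]‑3‑(hydroxymethyl)‑7‑methoxy‑2,3‑dihydro‑1‑benzofuran‑5‑yl]propan‑1‑ol | COc1cc([C@H]2Oc3c(OC)cc(CCCO)cc3[C@@H]2CO)ccc1OCc1ccccc1 | intermediate
11 | 3‑[(2S,3R)‑3‑(acetoxymethyl)‑2‑[4‑(benzyloxy)‑3‑methoxyphenyl]‑7‑methoxy‑2,3‑dihydro‑1‑benzofuran‑5‑yl]propyl acetate | COc1cc([C@H]2Oc3c(OC)cc(CCCOC(C)=O)cc3[C@@H]2COC(C)=O)ccc1OCc1ccccc1 | intermediate
12 | 3‑[(2S,3R)‑3‑(acetoxymethyl)‑2‑(4‑hydroxy‑3‑methoxyphenyl)‑7‑methoxy‑2,3‑dihydro‑1‑benzofuran‑5‑yl]propyl acetate | COc1cc([C@H]2Oc3c(OC)cc(CCCOC(C)=O)cc3[C@@H]2COC(C)=O)ccc1O | target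

**Step count**

Total steps: 6. Longest linear sequence: 6 (from 1).

**Steps most likely to fail**

1. Step 3. Migratory insertion into the trisubstituted, partly aromatic C2=C3 bond may be slower than protodeboronation of the electron‑rich boronic acid, or face selection by the diene may be poor. The fallback uses known chemistry and sets out from 6. Pd‑catalysed C2–H arylation by concerted metalation–deprotonation with 1‑(benzyloxy)‑4‑bromo‑2‑methoxybenzene (COc1cc(Br)ccc1OCc1ccccc1; Pd(OAc)2, PCy3·HBF4, PivOH, K2CO3, DMA, 100 °C) should give the flat ethyl 2‑aryl‑1‑benzofuran‑3‑carboxylate F1. Dissolving‑metal conjugate reduction with Mg in MeOH/THF, finished with catalytic NaOMe to complete methanolysis and trans equilibration, should give the racemic trans dimethyl ester F2. LiAlH4 reduction as in step 4 should give the racemic trans diol F3. Preparative HPLC on a chiral stationary phase separates the enantiomers, and the route is rejoined at 10.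

2. Step 6. Over‑reduction may occur, that is hydrogenolysis of the benzylic C2–O1 ring bond alongside O‑debenzylation. The fallback drops the protecting group and sets out from 6. The conjugate arylation is run as in step 3 with 2‑methoxy‑4‑(4,4,5,5‑tetramethyl‑1,3,2‑dioxaborolan‑2‑yl)phenol (COc1cc(B2OC(C)(C)C(C)(C)O2)ccc1O) to give the phenolic trans diester F4. LiAlH4 reduction should give the phenolic diol (triol) F5. Lipase‑catalysed transesterification (immobilised Candida antarctica lipase B, vinyl acetate, MTBE, 40 °C) should acetylate only the two primary alcohols and leave the phenol free, so the route is rejoined at 12.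

3. Step 2. Transmetalation of the alkylzinc may be slow, with protodehalogenation or β‑hydride elimination from the alkyl–Pd intermediate competing. The fallback sets out from 4. A Heck reaction with ethyl acrylate (C=CC(=O)OCC; Pd(OAc)2, n‑Bu4NBr, K2CO3, DMF, 90 °C) should give the (E)‑acrylate F6. Hydrogenation of the side‑chain C=C (H2 1 atm, Pd/C, EtOAc, rt, stopped after one equivalent, the aromatic furan ring being much slower) rejoins the route at 6.

**Further compounds**

F1 | step 3 | ethyl 2‑[4‑(benzyloxy)‑3‑methoxyphenyl]‑5‑(3‑ethoxy‑3‑oxopropyl)‑7‑methoxy‑1‑benzofuran‑3‑carboxylate | COc1cc(-c2oc3c(OC)cc(CCC(=O)OCC)cc3c2C(=O)OCC)ccc1OCc1ccccc1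
F2 | step 3 | methyl (2S*,3S*)‑2‑[4‑(benzyloxy)‑3‑methoxyphenyl]‑7‑methoxy‑5‑(3‑methoxy‑3‑oxopropyl)‑2,3‑dihydro‑1‑benzofuran‑3‑carboxylate (racemic trans, written as both enantiomers) | COc1cc([C@H]2Oc3c(OC)cc(CCC(=O)OC)cc3[C@@H]2C(=O)OC)ccc1OCc1ccccc1.COc1cc([C@@H]2Oc3c(OC)cc(CCC(=O)OC)cc3[C@H]2C(=O)OC)ccc1OCc1ccccc1
F3 | step 3 | 3‑[(2S*,3R*)‑2‑[4‑(benzyloxy)‑3‑methoxyphenyl]‑3‑(hydroxymethyl)‑7‑methoxy‑2,3‑dihydro‑1‑benzofuran‑5‑yl]propan‑1‑ol (racemic trans, written as both enantiomers) | COc1cc([C@H]2Oc3c(OC)cc(CCCO)cc3[C@@H]2CO)ccc1OCc1ccccc1.COc1cc([C@@H]2Oc3c(OC)cc(CCCO)cc3[C@H]2CO)ccc1OCc1ccccc1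
F4 | step 6 | ethyl (2S,3S)‑5‑(3‑ethoxy‑3‑oxopropyl)‑2‑(4‑hydroxy‑3‑methoxyphenyl)‑7‑methoxy‑2,3‑dihydro‑1‑benzofuran‑3‑carboxylate | COc1cc([C@H]2Oc3c(OC)cc(CCC(=O)OCC)cc3[C@@H]2C(=O)OCC)ccc1O
F5 | step 6 | 4‑[(2S,3R)‑3‑(hydroxymethyl)‑5‑(3‑hydroxypropyl)‑7‑methoxy‑2,3‑dihydro‑1‑benzofuran‑2‑yl]‑2‑methoxyphenol | COc1cc([C@H]2Oc3c(OC)cc(CCCO)cc3[C@@H]2CO)ccc1O
F6 | step 2 | ethyl (E)‑3‑[3‑(ethoxycarbonyl)‑7‑methoxy‑1‑benzofuran‑5‑yl]prop‑2‑enoate | CCOC(=O)/C=C/c1cc(OC)c2occ(C(=O)OCC)c2c1
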